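**Retrosynthetic overview**

- Numbering: ring A = C1(=CH2)–C2H2–C3H(OH)–C4H(Br)–C5Me2–C6 (spiro); ring B = C6–C7H2–C8H2–C9(Me)(OH)–C10H(Cl)–C11H2. The strategy rests on C4, a neopentyl CHBr between C5Me2 and the C3 carbinol: it can only be brominated through a C3 enol derivative whose double bond is fixed at C3=C4, away from the allylic C2.
- Endgame, read backwards: C9–Me by methyl addition to a C10 chloro ketone; C10–Cl (and with it C6) by catalyst-controlled chlorination of the symmetrical ring B ketone; cis C3–OH/C4–Br by dynamic asymmetric reduction of the C4 bromo C3 ketone; C4–Br by NBS/water on the C3(OMe)=C4 enol ether.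
- Key disconnection: C3=C4 of that enol ether, by ring-closing metathesis of a 2-methoxyalkene (made from an ester) with the vinyl group on C5.
- Acyclic precursor: C1–C2 by enol triflate/Reformatsky coupling; C5–C6 by Ireland–Claisen rearrangement of the prenyl ester of the ring B acid.
- Ring order: ring B is bought as the ketal-protected cyclohexane; ring A is the only ring made, closed in step 7.

Key step: step 7

Assumption: for each of the chiral catalysts of steps 9 and 11, the antipode that furnishes the drawn configuration is the one used.

**Route**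

Step 1
Reactants: 1 1,4-dioxaspiro[4.5]decane-8-carboxylic acid; 2 3-methylbut-2-en-1-ol (prenol)
Product: 3 3-methylbut-2-en-1-yl 1,4-dioxaspiro[4.5]decane-8-carboxylate
Conditions: EDC·HCl, DMAP (cat.), CH2Cl2, 0 °C to rt
Reagents that add atoms: none
Why: Steglich-type carbodiimide esterification of an unhindered acid with a primary allylic alcohol proceeds under neutral conditions that leave the dioxolane intact.

Step 2
Reactants: 3 3-methylbut-2-en-1-yl 1,4-dioxaspiro[4.5]decane-8-carboxylate
Product: 6 8-(2-methylbut-3-en-2-yl)-1,4-dioxaspiro[4.5]decane-8-carboxylic acid, via silyl ketene acetal 4 (not isolated), via trimethylsilyl ester 5 (not isolated)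
Conditions: LiN(iPr)2, THF, −78 °C; Me3SiCl/Et3N, −78 °C to rt, then 65 °C; H2O work-up (pH 4–5)
Reagents that add atoms: none
Why: Ireland–Claisen rearrangement: the tetrasubstituted silyl ketene acetal of the ring B ester undergoes a [3,3] shift through a chair transition state that joins the ester α-carbon (C6) to the dimethyl-substituted terminus of the prenyl group (C5), so both quaternary carbons and the vinyl group (future C4) arise together, and no stereocentre forms because ring B is symmetrical.

Step 3
Reactants: 6 8-(2-methylbut-3-en-2-yl)-1,4-dioxaspiro[4.5]decane-8-carboxylic acid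
Product: 8 1-[8-(2-methylbut-3-en-2-yl)-1,4-dioxaspiro[4.5]decan-8-yl]ethan-1-one, via dilithium gem-diolate 7 (not isolated)
Conditions: MeLi (3.5 equiv), Et2O, 0 °C to rt; poured into ice-water
Reagents that add atoms: methyllithium, [Li]C
Why: Organolithium conversion of a carboxylic acid into a methyl ketone: addition of MeLi to the lithium carboxylate stops at the dilithium gem-diolate, which releases the ketone only on hydrolysis, and a ketone flanked by two quaternary carbons does not take up a second equivalent.

Step 4
Reactants: 8 1-[8-(2-methylbut-3-en-2-yl)-1,4-dioxaspiro[4.5]decan-8-yl]ethan-1-one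
Product: 10 1-[8-(2-methylbut-3-en-2-yl)-1,4-dioxaspiro[4.5]decan-8-yl]ethenyl trifluoromethanesulfonate, via potassium enolate 9 (not isolated)
Conditions: KN(SiMe3)2, THF, −78 °C; PhNTf2, −78 °C to 0 °C
Reagents that add atoms: N-phenylbis(trifluoromethanesulfonimide), O=S(=O)(N(c1ccccc1)S(=O)(=O)C(F)(F)F)C(F)(F)F
Why: Enolate O-sulfonylation: the ketone has a single enolisable position (its methyl group), so triflation of the potassium enolate can only give the 1,1-disubstituted enol triflate that becomes the C1 methylene.

Step 5
Reactants: 10 1-[8-(2-methylbut-3-en-2-yl)-1,4-dioxaspiro[4.5]decan-8-yl]ethenyl trifluoromethanesulfonate; 11 methyl bromoacetate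
Product: 13 methyl 3-[8-(2-methylbut-3-en-2-yl)-1,4-dioxaspiro[4.5]decan-8-yl]but-3-enoate, via Reformatsky reagent 12 (not isolated)
Conditions: 11, Zn dust (Me3SiCl-activated), THF, 40 °C; then 10, Pd(PPh3)4 (5 mol%), THF/DMPU, 60 °C
Reagents that add atoms: none
Why: Negishi-type cross-coupling of a Reformatsky reagent: zerovalent palladium inserts into the vinyl C–OTf bond, the C-bound zinc enolate transmetalates and reductive elimination forms the C1–C2 bond, the neutral medium keeping the new double bond out of conjugation with the ester.

Step 6
Reactants: 13 methyl 3-[8-(2-methylbut-3-en-2-yl)-1,4-dioxaspiro[4.5]decan-8-yl]but-3-enoate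
Product: 14 8-(4-methoxypenta-1,4-dien-2-yl)-8-(2-methylbut-3-en-2-yl)-1,4-dioxaspiro[4.5]decane
Conditions: Cp2TiMe2 (2.5 equiv), toluene/THF, 65 °C, dark; filtration through basic alumina
Reagents that add atoms: dimethyltitanocene (Petasis reagent), C[Ti](C)(C1C=CC=C1)C1C=CC=C1
Why: Petasis methylenation: thermally generated Cp2Ti=CH2 converts the ester carbonyl into the 2-methoxyalkene through an oxatitanacyclobutane, and since the reagent is neither basic nor Lewis acidic the doubly allylic C2 methylene is undisturbed and the enol ether double bond is placed at C3 with no choice of enolisation direction involved.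

Step 7
Reactants: 14 8-(4-methoxypenta-1,4-dien-2-yl)-8-(2-methylbut-3-en-2-yl)-1,4-dioxaspiro[4.5]decane
Product: 15 11-methoxy-9,9-dimethyl-13-methylidene-1,4-dioxadispiro[4.2.5⁸.2⁵]pentadec-10-ene (ring A methyl enol ether C3(OMe)=C4 with the C1 methylene; ring B as the C9 dioxolane)
Conditions: second-generation Grubbs catalyst RuCl2(=CHPh)(H2IMes)(PCy3) (10 mol%), 1,4-benzoquinone (20 mol%), degassed toluene (0.005 M), 80 °C, argon sparge
Reagents that add atoms: none
Why: Ring-closing olefin metathesis: the 14-electron ruthenium alkylidene loads on the monosubstituted vinyl group on C5, adds across the 2-methoxyalkene in a [2+2] sense with ruthenium on the terminal CH2, and the ruthenacyclobutane opens to the C3=C4 double bond and Ru=CH2, ethylene leaving the solution. The closest known reaction type is the ruthenium- or molybdenum-catalysed ring-closing metathesis of acyclic alkyl and silyl enol ethers, themselves made by ester methylenation, to five- to seven-membered cyclic enol ethers. Ring A is closed as a six-membered ring by joining C3 to C4, the chain C4–C5–C6–C1–C2–C3 being already in place. No stereocentre is formed, C6 being non-stereogenic while ring B carries the symmetrical dioxolane. The step needs chemoselectivity among three alkenes: the 1,1-disubstituted C1 methylene on the quaternary C6 is too hindered to load and could only close a four-membered ring, the adjacent quaternary carbons C5 and C6 hold the reacting termini close (Thorpe–Ingold effect), and high dilution suppresses cross-metathesis. The product is the one enol derivative of the C3 ketone whose double bond points to C4 and away from the allylic C2.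

Step 8
Reactants: 15 11-methoxy-9,9-dimethyl-13-methylidene-1,4-dioxadispiro[4.2.5⁸.2⁵]pentadec-10-ene
Product: 16 racemic 10-bromo-9,9-dimethyl-13-methylidene-1,4-dioxadispiro[4.2.5⁸.2⁵]pentadecan-11-one (C4 bromo C3 ketone)
Conditions: NBS (1.0 equiv), NaHCO3, THF/H2O (4:1), 0 °C
Reagents that add atoms: N-bromosuccinimide, O=C1CCC(=O)N1Br; water, O
Why: Electrophilic bromination of an enol ether: Br+ from NBS adds to the β-carbon C4, water captures the C3 oxocarbenium ion and the hemiketal loses methanol, the enol ether being far more nucleophilic than the C1 methylene so that one equivalent of NBS should react only at C4, which is formed as a racemate at this stage.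

Step 9
Reactants: 16 racemic 10-bromo-9,9-dimethyl-13-methylidene-1,4-dioxadispiro[4.2.5⁸.2⁵]pentadecan-11-one
Product: 17 (10S,11R)-10-bromo-9,9-dimethyl-13-methylidene-1,4-dioxadispiro[4.2.5⁸.2⁵]pentadecan-11-ol (cis bromohydrin: C3 R and C4 S)
Conditions: RuCl(TsDPEN)(p-cymene) (2 mol%, antipode chosen for the (10S,11R) alcohol), HCO2H/Et3N (5:2), CH2Cl2, 25 °C
Reagents that add atoms: none
Why: Noyori–Ikariya asymmetric transfer hydrogenation with dynamic kinetic resolution of a cyclic α-bromo ketone: the axial C4–H exchanges through the C3 enol in the buffered medium while the ruthenium hydride (allylic C2 arm in the site an aryl group normally takes) reduces the (4S) ketone faster, delivering hydride along the equatorial trajectory at C3 because the axial one is blocked by the axial C5 methyl, so the axial C3 hydroxyl (R) ends cis to the equatorial C4 bromine (S), the catalyst fixing C3 and thereby selecting C4.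

Step 10
Reactants: 17 (10S,11R)-10-bromo-9,9-dimethyl-13-methylidene-1,4-dioxadispiro[4.2.5⁸.2⁵]pentadecan-11-ol
Product: 18 (8S,9R)-8-bromo-9-hydroxy-7,7-dimethyl-11-methylidenespiro[5.5]undecan-3-one (ring B C9 ketone)
Conditions: 1 M aq. HCl/THF (1:4), rt
Reagents that add atoms: water, O
Why: Acid-catalysed dioxolane hydrolysis under mild aqueous conditions should free the C9 ketone without touching the bromohydrin or moving the C1 methylene into the ring, C6 remaining non-stereogenic.

Step 11
Reactants: 18 (8S,9R)-8-bromo-9-hydroxy-7,7-dimethyl-11-methylidenespiro[5.5]undecan-3-one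
Product: 19 (2S,6S,8S,9R)-8-bromo-2-chloro-9-hydroxy-7,7-dimethyl-11-methylidenespiro[5.5]undecan-3-one (C10 chloro C9 ketone)
Conditions: trans-4,5-diphenylimidazolidine (20 mol%, as the single enantiomer that gives 19), 2-nitrobenzoic acid (20 mol%), NCS (1.0 equiv), MeCN, −25 °C
Reagents that add atoms: N-chlorosuccinimide, O=C1CCC(=O)N1Cl
Why: Enamine-catalysed enantioselective α-chlorination used as a desymmetrisation: in the ring B chair with C5 equatorial and C1 axial, chlorine can enter only on the face opposite the axial C1 arm (1,3-diaxial hindrance), and on that face the C2-symmetric amine accepts only the enamine towards C10, so choosing C10 over C8 makes C6 stereogenic (S) and places chlorine equatorial at C10 (S), cis to C5, which is also the thermodynamically preferred epimer.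

Step 12
Reactants: 19 (2S,6S,8S,9R)-8-bromo-2-chloro-9-hydroxy-7,7-dimethyl-11-methylidenespiro[5.5]undecan-3-one
Product: 20 (2S,3R,6S,8S,9R)-2-bromo-8-chloro-1,1,9-trimethyl-5-methylidenespiro[5.5]undecane-3,9-diol (target)
Conditions: CeCl3 (anhydrous, 4 equiv), MeMgBr (4 equiv), THF, −78 °C; then H2O/THF at −78 °C
Reagents that add atoms: methylmagnesium bromide, C[Mg]Br
Why: Organocerium 1,2-addition to an α-chloro ketone: the weakly basic methylcerium reagent should add without enolising C10 and attack C9 along the equatorial trajectory, on the side of the small axial C10–H, so that methyl ends equatorial and trans to chlorine and the tertiary hydroxyl axial and cis to it (C9 R), as in classical methyl-metal additions to 2-chlorocyclohexanones, while the C3 alkoxide is inert because oxygen and bromine are cis and the cold quench prevents rearrangement of the chlorohydrin alkoxide.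

**Compound list**

1 | 1,4-dioxaspiro[4.5]decane-8-carboxylic acid | OC(=O)C1CCC2(CC1)OCCO2 | starting material
2 | 3-methylbut-2-en-1-ol (prenol) | CC(C)=CCO | starting material
3 | 3-methylbut-2-en-1-yl 1,4-dioxaspiro[4.5]decane-8-carboxylate | CC(C)=CCOC(=O)C1CCC2(CC1)OCCO2 | intermediate
4 | silyl ketene acetal: trimethyl{[(3-methylbut-2-en-1-yl)oxy](1,4-dioxaspiro[4.5]decan-8-ylidene)methoxy}silane | CC(C)=CCOC(O[Si](C)(C)C)=C1CCC2(CC1)OCCO2 | intermediate (not isolated)
5 | trimethylsilyl 8-(2-methylbut-3-en-2-yl)-1,4-dioxaspiro[4.5]decane-8-carboxylate | C=CC(C)(C)C1(C(=O)O[Si](C)(C)C)CCC2(CC1)OCCO2 | intermediate (not isolated)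
6 | 8-(2-methylbut-3-en-2-yl)-1,4-dioxaspiro[4.5]decane-8-carboxylic acid | C=CC(C)(C)C1(C(=O)O)CCC2(CC1)OCCO2 | intermediate
7 | dilithium 1-[8-(2-methylbut-3-en-2-yl)-1,4-dioxaspiro[4.5]decan-8-yl]ethane-1,1-diolate | CC([O-])([O-])C1(C(C)(C)C=C)CCC2(CC1)OCCO2.[Li+].[Li+] | intermediate (not isolated)
8 | 1-[8-(2-methylbut-3-en-2-yl)-1,4-dioxaspiro[4.5]decan-8-yl]ethan-1-one | CC(=O)C1(C(C)(C)C=C)CCC2(CC1)OCCO2 | intermediate
9 | potassium 1-[8-(2-methylbut-3-en-2-yl)-1,4-dioxaspiro[4.5]decan-8-yl]ethen-1-olate | C=C([O-])C1(C(C)(C)C=C)CCC2(CC1)OCCO2.[K+] | intermediate (not isolated)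
10 | 1-[8-(2-methylbut-3-en-2-yl)-1,4-dioxaspiro[4.5]decan-8-yl]ethenyl trifluoromethanesulfonate | C=C(OS(=O)(=O)C(F)(F)F)C1(C(C)(C)C=C)CCC2(CC1)OCCO2 | intermediate
11 | methyl bromoacetate | COC(=O)CBr | starting material
12 | bromo(2-methoxy-2-oxoethyl)zinc (Reformatsky reagent) | COC(=O)C[Zn]Br | intermediate (not isolated)
13 | methyl 3-[8-(2-methylbut-3-en-2-yl)-1,4-dioxaspiro[4.5]decan-8-yl]but-3-enoate | COC(=O)CC(=C)C1(C(C)(C)C=C)CCC2(CC1)OCCO2 | intermediate
14 | 8-(4-methoxypenta-1,4-dien-2-yl)-8-(2-methylbut-3-en-2-yl)-1,4-dioxaspiro[4.5]decane | COC(=C)CC(=C)C1(C(C)(C)C=C)CCC2(CC1)OCCO2 | intermediate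
15 | 11-methoxy-9,9-dimethyl-13-methylidene-1,4-dioxadispiro[4.2.5⁸.2⁵]pentadec-10-ene | COC1=CC(C)(C)C2(CCC3(CC2)OCCO3)C(=C)C1 | intermediate
16 | racemic 10-bromo-9,9-dimethyl-13-methylidene-1,4-dioxadispiro[4.2.5⁸.2⁵]pentadecan-11-one | O=C1CC(=C)C2(CCC3(CC2)OCCO3)C(C)(C)C1Br | intermediate
17 | (10S,11R)-10-bromo-9,9-dimethyl-13-methylidene-1,4-dioxadispiro[4.2.5⁸.2⁵]pentadecan-11-ol | C=C1C[C@@H](O)[C@@H](Br)C(C)(C)C12CCC3(CC2)OCCO3 | intermediate
18 | (8S,9R)-8-bromo-9-hydroxy-7,7-dimethyl-11-methylidenespiro[5.5]undecan-3-one | C=C1C[C@@H](O)[C@@H](Br)C(C)(C)C12CCC(=O)CC2 | intermediate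
19 | (2S,6S,8S,9R)-8-bromo-2-chloro-9-hydroxy-7,7-dimethyl-11-methylidenespiro[5.5]undecan-3-one | C=C1C[C@@H](O)[C@@H](Br)C(C)(C)[C@]12CCC(=O)[C@@H](Cl)C2 | intermediate
20 | (2S,3R,6S,8S,9R)-2-bromo-8-chloro-1,1,9-trimethyl-5-methylidenespiro[5.5]undecane-3,9-diol | C=C1C[C@@H](O)[C@@H](Br)C(C)(C)[C@]12CC[C@@](C)(O)[C@@H](Cl)C2 | target

**Step count and risks**

Total steps: 12. Longest linear sequence: 12 steps (from compound 1).

The three steps most likely to fail:

1. Step 7 (ring-closing metathesis). The ruthenium carbene may form only slowly at a vinyl group flanked by two quaternary carbons. The catalyst may be drained into an unreactive alkoxy-substituted carbene by loading at the enol ether. Ruthenium hydride formed on catalyst decay may move the C3=C4 enol ether double bond into conjugation with the C1 methylene, which would destroy the regiochemical purpose of the step. The fallback sets out from ester 13 and comes back at enol ether 15. Compound 13 would be treated with the reduced titanium ethylidene reagent prepared from TiCl4, TMEDA, Zn, PbCl2 (cat.) and CH3CHBr2 in THF/CH2Cl2 (Takai–Utimoto conditions, 25 to 65 °C). The titanium alkylidene exchanges onto the C5 vinyl group and then olefinates the ester carbonyl intramolecularly, so C3=C4 is made by carbonyl–olefin metathesis without a ruthenium carbene and without handling the acid-sensitive triene 14. No compound outside the list is made (F0).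

2. Step 9 (dynamic asymmetric reduction). Epimerisation at the hindered C4 may be too slow, so that conversion stalls near one half. Enolisation towards the allylic C2 may move the C1 methylene into conjugation with the C3 ketone. Face selection by the transfer-hydrogenation catalyst may be weak for a ketone without an aryl group. The fallback sets out from racemic 16 and comes back at 17. It is a kinetic resolution by Corey–Bakshi–Shibata reduction with (S)-2-methyl-CBS-oxazaborolidine (20 mol%) and catecholborane (0.55 equiv) in toluene at −78 °C. With the C4 arm as the large group the catalyst delivers hydride to the face that gives C3 (R). For the (10S) ketone this is also the substrate-preferred equatorial trajectory, so that enantiomer should be reduced quickly to 17. The mismatched, unreacted (10R)-10-bromo-9,9-dimethyl-13-methylidene-1,4-dioxadispiro[4.2.5⁸.2⁵]pentadecan-11-one F1 would be removed by chromatography. Half of the material is given up in exchange for independence from C4 epimerisation and from basic conditions.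

3. Step 11 (desymmetrising chlorination). C8 and C10 differ only through the remote centres of ring A, so site selection rests wholly on the catalyst. Incomplete discrimination would lead into the C6-epimeric series, and double chlorination or loss of the catalyst to N-chlorination may also intervene. The fallback sets out from 18 and comes back at 19. Deprotonation that selects between the two α-methylenes would be done with lithium bis[(R)-1-phenylethyl]amide (2.2 equiv, or its mirror image, whichever removes the axial C10 proton) and LiCl in THF at −100 °C in the presence of Me3SiCl. This should give (2S,3R,6S)-2-bromo-1,1-dimethyl-5-methylidene-3,9-bis(trimethylsilyloxy)spiro[5.5]undec-8-ene F2, the C9=C10 silyl enol ether with the C3 hydroxyl also silylated. NCS in THF at −78 to 0 °C then chlorinates C10 on the face away from the axial C1 arm, and work-up with aqueous citric acid removes the C3 silyl group to give 19.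

Further compounds
F0 | step 7 | none | none
F1 | step 9 | (10R)-10-bromo-9,9-dimethyl-13-methylidene-1,4-dioxadispiro[4.2.5⁸.2⁵]pentadecan-11-one | C=C1CC(=O)[C@H](Br)C(C)(C)C12CCC3(CC2)OCCO3
F2 | step 11 | (2S,3R,6S)-2-bromo-1,1-dimethyl-5-methylidene-3,9-bis(trimethylsilyloxy)spiro[5.5]undec-8-ene | C=C1C[C@@H](O[Si](C)(C)C)[C@@H](Br)C(C)(C)[C@]12CCC(O[Si](C)(C)C)=CC2
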